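**Plan**

1. Ring names: A = the 1,4-dioxygenated ring (free OH para to its aryl ether O); B = the ring with OH and ArO on neighbouring carbons; C = the para-phenylene; D = the meta-phenylene.
2. Cuts: first the aryl C–O bond between the ring B carbon ortho to its OH and the oxygen on ring C, which opens the 18-membered ring (2 C of A, 3 C of B, 4 C of C, 3 C of D, 2 O, 4 CH2); then the two ArCH2–CH2Ar bridges (A–B and C–D, each traced back to a stilbene); last the ring A–O–ring D ether.
3. Enabling feature: ring B is a para-alkylphenol whose ortho carbon carries the oxygen of a second para-alkylphenol (ring C). This is the pattern left by ortho C–O oxidative coupling of two para-alkylphenols, so the macrocycle can be closed by oxidative dearomatisation of ring B.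
4. Forward order: Ullmann ether A–O–D, Heck to attach ring C, methylenation and Heck to attach ring B, diimide saturation, dibromination of ring B, oxidative macro-etherification, global hydrogenolysis. All four benzene rings are bought; the macrocycle is the only ring made.
5. Helpers: two Br on ring B (make it the ring that is oxidised and supply the leaving group), two Cl on ring C (block C-coupling), benzyl on the ring A oxygen. All are removed together in the last step.
6. Stereochemistry: the target has no stereocentre; alkene geometry is erased by reduction, and the one transient stereocentre (the quinol ether carbon) is erased on rearomatisation.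

Key step: step 7

Remark: the structure has no stereodescriptor and no stereogenic unit (the 18-membered ring is assumed to flip freely at room temperature), so the "single enantiomer" is one achiral compound and no asymmetric step is needed.

**Route**

Step 1
Reactants: 1 5-(benzyloxy)-2-bromobenzaldehyde; 2 3-vinylphenol
Product: 3 5-(benzyloxy)-2-(3-ethenylphenoxy)benzaldehyde
Conditions: CuI (10 mol%), N,N-dimethylglycine (30 mol%), Cs2CO3 (2 equiv), BHT (cat.), 1,4-dioxane, 90 °C
Reagents that add atoms: none
Why: Ullmann-type Cu(I)-catalysed C–O coupling, in which the ortho-formyl group speeds oxidative addition of the aryl bromide, the benzyl ether, aldehyde and styrene are inert to Cu(I)/carbonate, and the single phenol of 2 leaves no choice of oxygen.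

Step 2
Reactants: 3 5-(benzyloxy)-2-(3-ethenylphenoxy)benzaldehyde; 4 4-bromo-2,6-dichlorophenol
Product: 5 5-(benzyloxy)-2-{3-[(E)-2-(3,5-dichloro-4-hydroxyphenyl)ethenyl]phenoxy}benzaldehyde
Conditions: Pd(OAc)2 (5 mol%), P(o-tol)3 (10 mol%), NaOAc (2.5 equiv), DMF, 110 °C
Reagents that add atoms: none
Why: Mizoroki–Heck reaction in which Pd(0) inserts into the C–Br bond only (aryl chlorides are inert with P(o-tol)3), syn-insertion at the terminal styrene carbon and β-hydride elimination should give the E-stilbene, and the aldehyde and benzyl ether are spectators.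

Step 3
Reactants: 5 5-(benzyloxy)-2-{3-[(E)-2-(3,5-dichloro-4-hydroxyphenyl)ethenyl]phenoxy}benzaldehyde
Product: 6 4-[(E)-2-{3-[4-(benzyloxy)-2-ethenylphenoxy]phenyl}ethenyl]-2,6-dichlorophenol
Conditions: Ph3PCH3Br (2.2 equiv), KOtBu (3.2 equiv), THF, 0 °C → rt; aq. NH4Cl
Reagents that add atoms: methyltriphenylphosphonium bromide, C[P+](c1ccccc1)(c1ccccc1)c1ccccc1.[Br-]
Why: Wittig methylenation with the non-stabilised ylide Ph3P=CH2, in which one extra equivalent of base is taken up by the acidic dichlorophenol and returned on aqueous work-up.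

Step 4
Reactants: 6 4-[(E)-2-{3-[4-(benzyloxy)-2-ethenylphenoxy]phenyl}ethenyl]-2,6-dichlorophenol; 7 4-iodophenol
Product: 8 4-[(E)-2-{3-[4-(benzyloxy)-2-[(E)-2-(4-hydroxyphenyl)ethenyl]phenoxy]phenyl}ethenyl]-2,6-dichlorophenol
Conditions: Pd(OAc)2 (5 mol%), P(o-tol)3 (10 mol%), NaOAc (2.5 equiv), DMF, 90 °C
Reagents that add atoms: none
Why: Second Mizoroki–Heck reaction, in which the monosubstituted styrene reacts far faster than the internal stilbene, C–I reacts and C–Cl does not, and the E-alkene is expected (its geometry is erased in step 5).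

Step 5
Reactants: 8 4-[(E)-2-{3-[4-(benzyloxy)-2-[(E)-2-(4-hydroxyphenyl)ethenyl]phenoxy]phenyl}ethenyl]-2,6-dichlorophenol
Product: 9 4-[2-(3-{4-(benzyloxy)-2-[2-(4-hydroxyphenyl)ethyl]phenoxy}phenyl)ethyl]-2,6-dichlorophenol
Conditions: TsNHNH2 (10 equiv), NaOAc (10 equiv), DME–H2O, reflux, recharged until both alkenes are consumed
Reagents that add atoms: none
Why: Diimide reduction, in which HN=NH from thermal fragmentation of tosylhydrazide transfers H2 to both stilbene C=C bonds through a concerted cyclic transition state and spares the aryl chlorides and the benzyl ether that catalytic hydrogenation would endanger.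

Step 6
Reactants: 9 4-[2-(3-{4-(benzyloxy)-2-[2-(4-hydroxyphenyl)ethyl]phenoxy}phenyl)ethyl]-2,6-dichlorophenol
Product: 10 4-[2-(3-{4-(benzyloxy)-2-[2-(3,5-dibromo-4-hydroxyphenyl)ethyl]phenoxy}phenyl)ethyl]-2,6-dichlorophenol
Conditions: Br2 (2.05 equiv), t-BuNH2 (4.2 equiv), toluene–CH2Cl2, −78 → −30 °C
Reagents that add atoms: bromine, BrBr
Why: Amine-mediated ortho-bromination of a phenol (electrophilic aromatic substitution by the N-bromoamine on the hydrogen-bonded phenol), which should be specific for ring B because it alone has free positions ortho to a free OH (ring C is blocked by Cl and alkyl) and the ether-only rings A and D are not activated by the amine.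

Step 7
Reactants: 10 4-[2-(3-{4-(benzyloxy)-2-[2-(3,5-dibromo-4-hydroxyphenyl)ethyl]phenoxy}phenyl)ethyl]-2,6-dichlorophenol
Product: 12 bromo-dichloro O-benzyl dihydroptychantol A (Br on ring B ortho to OH; Cl on both ring C carbons ortho to the ether O), via macrocyclic para-quinol methyl ether 11 (not isolated)
Conditions: Tl(NO3)3·3H2O (1.1 equiv), MeOH–THF (4:1, ca. 1 mM), −20 → 0 °C; then Zn dust, AcOH, 0 °C → rt
Reagents that add atoms: none
Why: Tl(III) exchanges onto the phenol of ring B (the 2,6-dibromophenol, expected to be the more easily oxidised of the two halophenols) and removes two electrons to give a phenoxonium-type species; the hydroxyl oxygen of ring C adds to the bromine-bearing ortho carbon, bromide leaves from this ipso adduct, methanol caps the para carbon to give the para-quinol methyl ether 11, and zinc in acetic acid then returns two electrons so that methanol is lost and ring B rearomatises as a 2-aryloxyphenol. The closest known reaction type is the thallium(III) nitrate oxidation/zinc reduction of tethered pairs of o,o'-dihalogenated para-alkylphenols, the biomimetic phenol-coupling route to isodityrosine-type macrocyclic diaryl ethers. The 18-membered ring is closed by O–C(aryl) bond formation between the ring C oxygen and an ortho carbon of the dearomatised ring B, run at about 1 mM so that intramolecular capture outruns dimerisation. No stereocentre remains, because the methoxy-bearing carbon of 11 forms as a racemate and becomes planar again on reduction. The step needs (i) oxidation of ring B and not ring C, secured by Br versus Cl (lower oxidation potential and the better ipso leaving group on ring B), (ii) O- and not C-coupling, secured because every ortho and para carbon of the ring C phenol is blocked by Cl or alkyl, and (iii) a single regiochemical outcome, secured because the two ortho carbons of ring B are equivalent. Ring B units that are only capped by methanol without cyclising should be reduced back to 10 by the zinc and can be resubmitted.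

Step 8
Reactants: 12 bromo-dichloro O-benzyl dihydroptychantol A
Product: 13 dihydroptychantol A
Conditions: H2 (1 atm), 10% Pd/C, NaOAc (4 equiv), MeOH–EtOAc, rt
Reagents that add atoms: none
Why: Heterogeneous Pd-catalysed hydrogenolysis, which should cleave the benzyl ether and the three aryl–halogen bonds (acetate takes up HX) in one operation while the diaryl ethers and ethano bridges are stable, giving the achiral target.

**Compound list**

1 | 5-(benzyloxy)-2-bromobenzaldehyde | O=Cc1cc(OCc2ccccc2)ccc1Br | starting material
2 | 3-vinylphenol (3-ethenylphenol) | C=Cc1cccc(O)c1 | starting material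
3 | 5-(benzyloxy)-2-(3-ethenylphenoxy)benzaldehyde | O=Cc1cc(OCc2ccccc2)ccc1Oc1cccc(C=C)c1 | intermediate
4 | 4-bromo-2,6-dichlorophenol | Oc1c(Cl)cc(Br)cc1Cl | starting material
5 | 5-(benzyloxy)-2-{3-[(E)-2-(3,5-dichloro-4-hydroxyphenyl)ethenyl]phenoxy}benzaldehyde | O=Cc1cc(OCc2ccccc2)ccc1Oc1cccc(/C=C/c2cc(Cl)c(O)c(Cl)c2)c1 | intermediate
6 | 4-[(E)-2-{3-[4-(benzyloxy)-2-ethenylphenoxy]phenyl}ethenyl]-2,6-dichlorophenol | C=Cc1cc(OCc2ccccc2)ccc1Oc1cccc(/C=C/c2cc(Cl)c(O)c(Cl)c2)c1 | intermediate
7 | 4-iodophenol | Oc1ccc(I)cc1 | starting material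
8 | 4-[(E)-2-{3-[4-(benzyloxy)-2-[(E)-2-(4-hydroxyphenyl)ethenyl]phenoxy]phenyl}ethenyl]-2,6-dichlorophenol (E,E) | Oc1ccc(/C=C/c2cc(OCc3ccccc3)ccc2Oc2cccc(/C=C/c3cc(Cl)c(O)c(Cl)c3)c2)cc1 | intermediate
9 | 4-[2-(3-{4-(benzyloxy)-2-[2-(4-hydroxyphenyl)ethyl]phenoxy}phenyl)ethyl]-2,6-dichlorophenol | Oc1ccc(CCc2cc(OCc3ccccc3)ccc2Oc2cccc(CCc3cc(Cl)c(O)c(Cl)c3)c2)cc1 | intermediate
10 | 4-[2-(3-{4-(benzyloxy)-2-[2-(3,5-dibromo-4-hydroxyphenyl)ethyl]phenoxy}phenyl)ethyl]-2,6-dichlorophenol | Oc1c(Br)cc(CCc2cc(OCc3ccccc3)ccc2Oc2cccc(CCc3cc(Cl)c(O)c(Cl)c3)c2)cc1Br | intermediate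
11 | macrocyclic para-quinol methyl ether, racemic: ring B as a 6-bromo-4-methoxycyclohexa-2,5-dienone whose C2 carries the ring C oxygen and whose C4 carries OMe and the ethano bridge to ring A; ring C 2,6-dichloro, ring A O-benzyl | O=C1C(Br)=CC2(OC)C=C1Oc1c(Cl)cc(cc1Cl)CCc1cccc(c1)Oc1ccc(OCc3ccccc3)cc1CC2 | intermediate (not isolated)
12 | bromo-dichloro O-benzyl dihydroptychantol A: ring A hydroxyl benzylated, Br on ring B ortho to its OH on the side away from the ether oxygen, Cl on both ring C carbons ortho to the ether oxygen | Oc1c(Br)cc2cc1Oc1c(Cl)cc(cc1Cl)CCc1cccc(c1)Oc1ccc(OCc3ccccc3)cc1CC2 | intermediate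
13 | dihydroptychantol A | Oc1ccc2c(c1)CCc1ccc(O)c(c1)Oc1ccc(cc1)CCc1cccc(c1)O2 | target

**Count**

Total steps: 8. Longest linear sequence: 8 steps (1 → 13, fully linear).

**Steps most likely to fail**

Step 7. The oxidised ring B may be captured by methanol or by a carbon of the electron-rich ring A instead of by the ring C oxygen. The wrong phenol (ring C) may be oxidised. Intermolecular coupling may lead to oligomers. Fallback (sets out from 3, comes back at 13): the macrocycle is closed by a copper-catalysed substitution instead of an oxidation.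
- Heck reaction of 3 with 7 (Pd(OAc)2, P(o-tol)3, NaOAc, DMF) should give 5-(benzyloxy)-2-{3-[(E)-2-(4-hydroxyphenyl)ethenyl]phenoxy}benzaldehyde F1.
- Methylenation (Ph3PCH3Br, KOtBu, THF) should give 4-[(E)-2-{3-[4-(benzyloxy)-2-ethenylphenoxy]phenyl}ethenyl]phenol F2.
- A C–I-selective Heck reaction with 2-bromo-4-iodoanisole should give 4-[(E)-2-{3-[4-(benzyloxy)-2-[(E)-2-(3-bromo-4-methoxyphenyl)ethenyl]phenoxy]phenyl}ethenyl]phenol F3.
- Diimide reduction as in step 5 should give 4-[2-(3-{4-(benzyloxy)-2-[2-(3-bromo-4-methoxyphenyl)ethyl]phenoxy}phenyl)ethyl]phenol F4.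
- Intramolecular Ullmann etherification under high dilution (CuI, N,N-dimethylglycine, Cs2CO3, dioxane, 100 °C, ca. 2 mM) should give O-benzyl O-methyl dihydroptychantol A F5.
- BBr3 (CH2Cl2, −78 → 0 °C) then cleaves the methyl and benzyl ethers to give 13.

Step 6. Site selectivity may be lost in the second bromination, with electrophilic attack on the electron-rich ring A (ortho to the benzyloxy group) or ipso attack on ring C instead of the remaining ortho position of ring B. Fallback (sets out from 6, comes back at 10): the bromines are brought in on the aryl halide, so no electrophilic bromination is run on the scaffold. Heck reaction of 6 with 2,6-dibromo-4-iodophenol under ligand-free conditions (Pd(OAc)2, Bu4NCl, NaHCO3, DMF, 60–70 °C; C–I reacts, the hindered C–Br bonds should not) should give 4-[(E)-2-{3-[4-(benzyloxy)-2-[(E)-2-(3,5-dibromo-4-hydroxyphenyl)ethenyl]phenoxy]phenyl}ethenyl]-2,6-dichlorophenol F6. Diimide reduction as in step 5 then gives 10.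

Step 8. Hydrodechlorination may stall at the two hindered chlorides flanking the ether oxygen after the benzyl group and the bromide have gone, leaving chlorinated macrocycles. Fallback (sets out from 12, comes back at 13): the halogens are removed first by homogeneous transfer hydrodehalogenation ((IPr)Pd(allyl)Cl cat., NaOtBu, i-PrOH, 60 °C), in which a soluble Pd–H species formed from isopropoxide replaces all three halogens and leaves the benzyl ether. This should give O-benzyl dihydroptychantol A F7. Hydrogenolysis of the benzyl ether alone (H2, Pd/C, EtOAc–MeOH) then gives 13.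

**Further compounds**

F1 | step 7 | 5-(benzyloxy)-2-{3-[(E)-2-(4-hydroxyphenyl)ethenyl]phenoxy}benzaldehyde | O=Cc1cc(OCc2ccccc2)ccc1Oc1cccc(/C=C/c2ccc(O)cc2)c1
F2 | step 7 | 4-[(E)-2-{3-[4-(benzyloxy)-2-ethenylphenoxy]phenyl}ethenyl]phenol | C=Cc1cc(OCc2ccccc2)ccc1Oc1cccc(/C=C/c2ccc(O)cc2)c1
F3 | step 7 | 4-[(E)-2-{3-[4-(benzyloxy)-2-[(E)-2-(3-bromo-4-methoxyphenyl)ethenyl]phenoxy]phenyl}ethenyl]phenol | COc1ccc(/C=C/c2cc(OCc3ccccc3)ccc2Oc2cccc(/C=C/c3ccc(O)cc3)c2)cc1Br
F4 | step 7 | 4-[2-(3-{4-(benzyloxy)-2-[2-(3-bromo-4-methoxyphenyl)ethyl]phenoxy}phenyl)ethyl]phenol | COc1ccc(CCc2cc(OCc3ccccc3)ccc2Oc2cccc(CCc3ccc(O)cc3)c2)cc1Br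
F5 | step 7 | O-benzyl (ring A) O-methyl (ring B) dihydroptychantol A | COc1ccc2cc1Oc1ccc(cc1)CCc1cccc(c1)Oc1ccc(OCc3ccccc3)cc1CC2
F6 | step 6 | 4-[(E)-2-{3-[4-(benzyloxy)-2-[(E)-2-(3,5-dibromo-4-hydroxyphenyl)ethenyl]phenoxy]phenyl}ethenyl]-2,6-dichlorophenol | Oc1c(Br)cc(/C=C/c2cc(OCc3ccccc3)ccc2Oc2cccc(/C=C/c3cc(Cl)c(O)c(Cl)c3)c2)cc1Br
F7 | step 8 | O-benzyl (ring A) dihydroptychantol A | Oc1ccc2cc1Oc1ccc(cc1)CCc1cccc(c1)Oc1ccc(OCc3ccccc3)cc1CC2
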